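The ring C–O–ring D diaryl ether is disconnected, with ring D carried as a 2-pyrone. In ring D the oxygen-bearing carbon and the carbon holding the CH2CH2 bridge to ring A are 1,3-related, like C4 and C6 of 4-hydroxy-6-methyl-2-pyrone, whose C4 is a vinylogous acyl carbon and whose methyl group is acidic. In the key step the ring C phenoxide displaces bromide from C4 of a 4-bromo-2-pyrone, making that ether bond and the 19-membered ring in one operation. The precursor is the open chain in which rings A, B and C are already joined: the ring A side chain ends in the 4-bromo-2-pyrone, and ring C carries one free phenol beside a benzyl ether.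

Key step: step 12

Remark on the chemistry: the nucleophilic ring C phenol is carried as its triisopropylsilyl ether and released only in the step before ring closure, because a free phenol would not pass the ylide, dianion and PBr3 steps, and the phenol/bromopyrone pair should exist only briefly.

Step 1
Reactants: 1 4-(benzyloxy)-3-hydroxybenzaldehyde
Product: 2 4-(benzyloxy)-3-(triisopropylsilyloxy)benzaldehyde
Conditions: TIPSCl, imidazole, DMF, rt
Reagents that add atoms: triisopropylsilyl chloride, CC(C)[Si](Cl)(C(C)C)C(C)C
Why: O-silylation of the phenol with a silyl chloride and imidazole should proceed cleanly, and the bulky aryl silyl ether is chosen to withstand the later basic and acidic steps.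

Step 2
Reactants: 2 4-(benzyloxy)-3-(triisopropylsilyloxy)benzaldehyde
Product: 3 [4-(benzyloxy)-3-(triisopropylsilyloxy)phenyl]methanol
Conditions: NaBH4, MeOH/THF, 0 °C
Reagents that add atoms: none
Why: Borohydride reduction of an aromatic aldehyde is fast at 0 °C and leaves the benzyl and silyl ethers untouched.

Step 3
Reactants: 3 [4-(benzyloxy)-3-(triisopropylsilyloxy)phenyl]methanol
Product: 4 1-(benzyloxy)-4-(bromomethyl)-2-(triisopropylsilyloxy)benzene
Conditions: PBr3, CH2Cl2, 0 °C
Reagents that add atoms: phosphorus tribromide, BrP(Br)Br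
Why: Deoxybromination of an electron-rich benzylic alcohol with PBr3 (phosphite ester, then displacement by bromide) is reliable at 0 °C and is tolerated by aryl silyl ethers.

Step 4
Reactants: 4 1-(benzyloxy)-4-(bromomethyl)-2-(triisopropylsilyloxy)benzene
Product: 5 [4-(benzyloxy)-3-(triisopropylsilyloxy)benzyl]triphenylphosphonium bromide
Conditions: PPh3, toluene, 110 °C
Reagents that add atoms: triphenylphosphine, c1ccc(cc1)P(c1ccccc1)c1ccccc1
Why: SN2 quaternisation of triphenylphosphine by a benzylic bromide should give the salt, which precipitates from toluene.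

Step 5
Reactants: 6 3-hydroxy-4-methoxybenzyl alcohol, 7 4-fluorobenzaldehyde
Product: 8 4-[5-(hydroxymethyl)-2-methoxyphenoxy]benzaldehyde
Conditions: K2CO3, DMF, 120 °C
Reagents that add atoms: none
Why: Nucleophilic aromatic substitution (SNAr): the phenoxide displaces fluoride para to the formyl group, while carbonate does not ionise the benzylic alcohol, so only the phenol oxygen is arylated.

Step 6
Reactants: 5 [4-(benzyloxy)-3-(triisopropylsilyloxy)benzyl]triphenylphosphonium bromide, 8 4-[5-(hydroxymethyl)-2-methoxyphenoxy]benzaldehyde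
Product: 10 {3-[4-(2-{4-(benzyloxy)-3-(triisopropylsilyloxy)phenyl}ethenyl)phenoxy]-4-methoxyphenyl}methanol (E/Z mixture), via phosphonium ylide 9 (not isolated)
Conditions: NaHMDS, THF, 0 °C; then 8, 0 °C to rt
Reagents that add atoms: none
Why: Wittig olefination with a preformed semi-stabilised benzylic ylide should join rings B and C; the free benzylic alcohol is far less acidic than the phosphonium salt and does not quench the ylide, and the alkene geometry is irrelevant because the double bond is reduced next.

Step 7
Reactants: 10 {3-[4-(2-{4-(benzyloxy)-3-(triisopropylsilyloxy)phenyl}ethenyl)phenoxy]-4-methoxyphenyl}methanol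
Product: 11 {3-[4-(2-{4-(benzyloxy)-3-(triisopropylsilyloxy)phenyl}ethyl)phenoxy]-4-methoxyphenyl}methanol
Conditions: TsNHNH2, NaOAc, DME/H2O, reflux
Reagents that add atoms: none
Why: Diimide reduction (concerted transfer of two hydrogens from HN=NH generated in the flask) saturates the stilbene double bond and cannot cleave the aryl benzyl ether, the benzylic alcohol or the silyl ether.

Step 8
Reactants: 11 {3-[4-(2-{4-(benzyloxy)-3-(triisopropylsilyloxy)phenyl}ethyl)phenoxy]-4-methoxyphenyl}methanol
Product: 12 benzylic bromide of 11: ring A carries OMe, the para CH2Br and the meta aryloxy group; ring C keeps OBn and OTIPS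
Conditions: PBr3, CH2Cl2, 0 °C; crude product used at once
Reagents that add atoms: phosphorus tribromide, BrP(Br)Br
Why: Deoxybromination with PBr3 should convert the para-methoxybenzylic alcohol quickly at 0 °C, and the reactive bromide is carried on without chromatography.

Step 9
Reactants: 12 ring A benzylic bromide, 13 4-hydroxy-6-methyl-2-pyrone
Product: 15 4-hydroxy-6-(2-arylethyl)-2-pyrone in which the aryl group is ring A of the A–B–C chain (ring C: OBn, OTIPS), via dilithio pyrone dianion 14 (not isolated)
Conditions: 13 (3 equiv), LDA (2 equiv per 13), THF/DMPU, -78 °C; then 12, -78 to 0 °C; aq. HCl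
Reagents that add atoms: none
Why: Alkylation of the dianion of a vinylogous acid: the second deprotonation occurs at the 6-methyl group and this carbanion, the most basic site, attacks the benzylic bromide by SN2, giving the CH2CH2 bridge between ring A and the pyrone.

Step 10
Reactants: 15 4-hydroxy-6-(2-arylethyl)-2-pyrone (ring C: OBn, OTIPS)
Product: 16 4-bromo-6-(2-arylethyl)-2-pyrone (ring C: OBn, OTIPS)
Conditions: PBr3, DMF, 0 to 60 °C
Reagents that add atoms: phosphorus tribromide, BrP(Br)Br
Why: Deoxybromination of the vinylogous acid by Vilsmeier-type activation: the bromoiminium species from PBr3 and DMF activates the C4 oxygen and bromide then enters by addition–elimination, as in the standard preparation of 4-bromo-6-methyl-2-pyrone.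

Step 11
Reactants: 16 4-bromo-6-(2-arylethyl)-2-pyrone (ring C: OBn, OTIPS)
Product: 17 open-chain phenol with 4-bromo-2-pyrone end (ring C: OBn para and free OH meta to the CH2CH2 chain)
Conditions: TBAF, AcOH (1:1.2), THF, 0 °C; used directly
Reagents that add atoms: none
Why: Fluoride desilylation of the aryl silyl ether under acetic acid buffering should release the phenol in its neutral form, so that no phenoxide is present to attack the bromopyrone before the dilution step.

Step 12
Reactants: 17 open-chain phenol with 4-bromo-2-pyrone end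
Product: 18 macrocyclic 4-aryloxy-2-pyrone, O-benzyl (19-membered ring)
Conditions: K2CO3, DMF, 60 °C, syringe-pump addition of 17, final about 2 mM
Reagents that add atoms: none
Why: Carbonate ionises the ring C phenol, and the phenoxide adds to C4 of the pyrone, the beta carbon of the unsaturated lactone, giving a lactone enolate with a tetrahedral C4 that collapses by expelling bromide (conjugate addition–elimination, a vinylogous acyl substitution). The closest known reactions are the intermolecular displacement of halide from 4-halo-2-pyrones and 4-halocoumarins by phenoxides and the macrocyclic SNAr etherifications used for cyclophane diaryl ethers. The 19-membered ring closes in 19-exo-trig mode, since the accepting C3=C4 bond lies outside the new ring, and the flexible CH2CH2 links keep the closure free of strain. No stereocentre is formed. The step needs site selectivity for C4 over C2 and C6, secured because only addition at C4 becomes irreversible through loss of bromide, and it needs a single nucleophile, secured by the benzyl ether on the neighbouring ring C oxygen. Ring closure should win over oligomerisation because 17 is added slowly to the base and never accumulates.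

Step 13
Reactants: 18 macrocyclic 4-aryloxy-2-pyrone, 19 phenyl vinyl sulfoxide
Product: 22 O-benzyl ether of the target macrocycle, via bicyclic lactone cycloadduct 20 (not isolated), via sulfinyl cyclohexadiene 21 (not isolated)
Conditions: 19 (excess), o-xylene, 140 °C, sealed tube
Reagents that add atoms: none
Why: Diels–Alder addition of the vinyl sulfoxide across C3 and C6 of the donor-substituted pyrone, retro-Diels–Alder loss of CO2 and thermal syn-elimination of benzenesulfenic acid should give ring D with two new CH carbons; either orientation of the dienophile leads to the same arene.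

Step 14
Reactants: 22 O-benzyl ether of the target macrocycle
Product: 23 CNP0132125.0
Conditions: H2 (1 atm), Pd/C, EtOAc/MeOH, rt
Reagents that add atoms: none
Why: Hydrogenolysis of the aryl benzyl ether over Pd/C should free the ring C phenol, while the diaryl ethers, the methyl ether and the bibenzyl bridges are inert.

Compound list
1 | 4-(benzyloxy)-3-hydroxybenzaldehyde | O=Cc1ccc(OCc2ccccc2)c(O)c1 | starting material
2 | 4-(benzyloxy)-3-(triisopropylsilyloxy)benzaldehyde | O=Cc1ccc(OCc2ccccc2)c(O[Si](C(C)C)(C(C)C)C(C)C)c1 | intermediate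
3 | [4-(benzyloxy)-3-(triisopropylsilyloxy)phenyl]methanol | OCc1ccc(OCc2ccccc2)c(O[Si](C(C)C)(C(C)C)C(C)C)c1 | intermediate
4 | 1-(benzyloxy)-4-(bromomethyl)-2-(triisopropylsilyloxy)benzene | BrCc1ccc(OCc2ccccc2)c(O[Si](C(C)C)(C(C)C)C(C)C)c1 | intermediate
5 | [4-(benzyloxy)-3-(triisopropylsilyloxy)benzyl]triphenylphosphonium bromide | [Br-].c1ccc(cc1)[P+](Cc1ccc(OCc2ccccc2)c(O[Si](C(C)C)(C(C)C)C(C)C)c1)(c1ccccc1)c1ccccc1 | intermediate
6 | 3-hydroxy-4-methoxybenzyl alcohol | COc1ccc(CO)cc1O | starting material
7 | 4-fluorobenzaldehyde | O=Cc1ccc(F)cc1 | starting material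
8 | 4-[5-(hydroxymethyl)-2-methoxyphenoxy]benzaldehyde | COc1ccc(CO)cc1Oc1ccc(C=O)cc1 | intermediate
9 | ylide of 5, [4-(benzyloxy)-3-(triisopropylsilyloxy)benzylidene]triphenylphosphorane (not isolated) | c1ccc(cc1)P(=Cc1ccc(OCc2ccccc2)c(O[Si](C(C)C)(C(C)C)C(C)C)c1)(c1ccccc1)c1ccccc1 | intermediate
10 | stilbene joining rings B and C, ring A with CH2OH, E/Z mixture | COc1ccc(CO)cc1Oc1ccc(C=Cc2ccc(OCc3ccccc3)c(O[Si](C(C)C)(C(C)C)C(C)C)c2)cc1 | intermediate
11 | bibenzyl alcohol, rings A, B and C joined, ring A with CH2OH | COc1ccc(CO)cc1Oc1ccc(CCc2ccc(OCc3ccccc3)c(O[Si](C(C)C)(C(C)C)C(C)C)c2)cc1 | intermediate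
12 | ring A benzylic bromide of 11 | COc1ccc(CBr)cc1Oc1ccc(CCc2ccc(OCc3ccccc3)c(O[Si](C(C)C)(C(C)C)C(C)C)c2)cc1 | intermediate
13 | 4-hydroxy-6-methyl-2-pyrone | Cc1cc(O)cc(=O)o1 | starting material
14 | dilithium dianion of 13, deprotonated at the 4-OH and the 6-methyl group (not isolated) | [Li+].[Li+].[CH2-]c1cc([O-])cc(=O)o1 | intermediate
15 | 4-hydroxy-2-pyrone linked at C6 by CH2CH2 to ring A; ring C with OBn and OTIPS | COc1ccc(CCc2cc(O)cc(=O)o2)cc1Oc1ccc(CCc2ccc(OCc3ccccc3)c(O[Si](C(C)C)(C(C)C)C(C)C)c2)cc1 | intermediate
16 | 4-bromo-2-pyrone analogue of 15; ring C with OBn and OTIPS | COc1ccc(CCc2cc(Br)cc(=O)o2)cc1Oc1ccc(CCc2ccc(OCc3ccccc3)c(O[Si](C(C)C)(C(C)C)C(C)C)c2)cc1 | intermediate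
17 | open-chain phenol with 4-bromo-2-pyrone end; ring C with OBn and free OH | COc1ccc(CCc2cc(Br)cc(=O)o2)cc1Oc1ccc(CCc2ccc(OCc3ccccc3)c(O)c2)cc1 | intermediate
18 | macrocyclic 4-aryloxy-2-pyrone, O-benzyl, 19-membered ring | COc1ccc2cc1Oc1ccc(cc1)CCc1ccc(OCc3ccccc3)c(c1)Oc1cc(=O)oc(c1)CC2 | intermediate
19 | phenyl vinyl sulfoxide (racemic at sulfur) | C=CS(=O)c1ccccc1 | starting material
20 | bicyclic lactone cycloadduct of 18 and 19, 2-oxabicyclo[2.2.2]oct-5-en-3-one core, sulfinyl carbon next to the alkyl-bearing bridgehead, diastereomer mixture (not isolated) | COc1ccc2cc1Oc1ccc(cc1)CCc1ccc(OCc3ccccc3)c(c1)OC1=CC3(CC2)OC(=O)C1CC3S(=O)c1ccccc1 | intermediate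
21 | sulfinyl cyclohexa-1,3-diene after loss of CO2, diastereomer mixture (not isolated) | COc1ccc2cc1Oc1ccc(cc1)CCc1ccc(OCc3ccccc3)c(c1)OC1=CCC(S(=O)c3ccccc3)C(CC2)=C1 | intermediate
22 | O-benzyl ether of the target macrocycle | COc1ccc2cc1Oc1ccc(cc1)CCc1ccc(OCc3ccccc3)c(c1)Oc1cccc(c1)CC2 | intermediate
23 | CNP0132125.0, no stereocentres | COc1ccc2cc1Oc1ccc(cc1)CCc1ccc(O)c(c1)Oc1cccc(c1)CC2 | target

Total step count: 14. Longest linear sequence: 13 steps (compound 1 to compound 23 through steps 1 to 4 and 6 to 14); step 5 is a one-step side branch.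

Steps most likely to fail

Step 12. Intermolecular etherification may outrun ring closure and give oligomers, or the phenoxide may attack the lactone carbonyl and open the pyrone. The fallback sets out from 16 and returns at 22; it makes the arene first and the ether second. Heating 16 with phenyl vinyl sulfoxide 19 in o-xylene at 140 °C should run the same cycloaddition, CO2 loss and sulfenic acid elimination on the open chain. It passes through the bicyclic lactone cycloadduct F1 and the sulfinyl cyclohexadiene F2, neither isolated, and gives the meta-bromoarene silyl ether F3. Buffered TBAF then frees the bromo phenol F4. An intramolecular Ullmann etherification (CuO, K2CO3, pyridine, 115 °C, high dilution) forms the same ring C–O–ring D bond and delivers 22.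

Step 13. The donor-substituted, partly aromatic pyrone may add the dienophile so slowly that the sulfoxide decomposes thermally before it reacts. The fallback sets out from 18 and returns at 22. Phenyl vinyl sulfone, which is more electron-poor and thermally robust, is heated with 18 in o-dichlorobenzene at 180 °C. The bicyclic lactone sulfone F5, not isolated, loses CO2 to give the sulfonyl cyclohexadiene F6. DBU in THF at rt then eliminates benzenesulfinate by an E1cB process and aromatises ring D to 22.

Step 10. The HBr released may cleave the aryl silyl ether, or the bromoiminium reagent may formylate the electron-rich rings. The fallback sets out from 15 and returns at 18; it replaces bromide by a sulfonate leaving group that is installed under basic conditions. TsCl and Et3N in CH2Cl2 at 0 °C give the 4-tosyloxy-2-pyrone silyl ether F7. TBAF/AcOH frees the phenol tosylate F8. K2CO3 in DMF at high dilution then closes the ring by addition–elimination at C4 with loss of tosylate, giving 18. This relies on the known displacement of 4-sulfonyloxy groups on 2-pyrones and coumarins by heteroatom nucleophiles; tosyl transfer to the phenoxide by attack at sulfur is the competing pathway.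

Further compounds
F1 | step 12 | bicyclic lactone cycloadduct of 16 and 19, bromine on the ring alkene, diastereomer mixture (not isolated) | COc1ccc(CCC23OC(=O)C(CC2S(=O)c4ccccc4)C(Br)=C3)cc1Oc1ccc(CCc2ccc(OCc3ccccc3)c(O[Si](C(C)C)(C(C)C)C(C)C)c2)cc1
F2 | step 12 | bromo sulfinyl cyclohexa-1,3-diene after loss of CO2 (not isolated) | COc1ccc(CCC2=CC(Br)=CCC2S(=O)c4ccccc4)cc1Oc1ccc(CCc2ccc(OCc3ccccc3)c(O[Si](C(C)C)(C(C)C)C(C)C)c2)cc1
F3 | step 12 | open-chain meta-bromoarene (ring D with Br), ring C with OBn and OTIPS | COc1ccc(CCc2cccc(Br)c2)cc1Oc1ccc(CCc2ccc(OCc3ccccc3)c(O[Si](C(C)C)(C(C)C)C(C)C)c2)cc1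
F4 | step 12 | open-chain meta-bromoarene with free ring C phenol | COc1ccc(CCc2cccc(Br)c2)cc1Oc1ccc(CCc2ccc(OCc3ccccc3)c(O)c2)cc1
F5 | step 13 | bicyclic lactone cycloadduct of 18 and phenyl vinyl sulfone, diastereomer mixture (not isolated) | COc1ccc2cc1Oc1ccc(cc1)CCc1ccc(OCc3ccccc3)c(c1)OC1=CC3(CC2)OC(=O)C1CC3S(=O)(=O)c1ccccc1
F6 | step 13 | macrocyclic phenylsulfonyl cyclohexa-1,3-diene after loss of CO2, racemic | COc1ccc2cc1Oc1ccc(cc1)CCc1ccc(OCc3ccccc3)c(c1)OC1=CCC(S(=O)(=O)c3ccccc3)C(CC2)=C1
F7 | step 10 | 4-tosyloxy-2-pyrone analogue of 16, ring C with OBn and OTIPS | COc1ccc(CCc2cc(OS(=O)(=O)c3ccc(C)cc3)cc(=O)o2)cc1Oc1ccc(CCc2ccc(OCc3ccccc3)c(O[Si](C(C)C)(C(C)C)C(C)C)c2)cc1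
F8 | step 10 | 4-tosyloxy-2-pyrone analogue of 17, free ring C phenol | COc1ccc(CCc2cc(OS(=O)(=O)c3ccc(C)cc3)cc(=O)o2)cc1Oc1ccc(CCc2ccc(OCc3ccccc3)c(O)c2)cc1
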